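(The numbers of this flask were drawn at random within sensible limits; no experiment stands behind them.)

Two questions stand over these flasks: how much target each holds at the end, and how that row runs.

the same everywhere: gas phase 12 mM (held); free catalyst 4.5 mM; time 2.5 min
- Thursday's: substrate 0.030 M
- Tuesday's: substrate 0.080 M
- Monday's: substrate 0.25 M
- Sunday's: substrate 0.80 M
- Wednesday's: substrate 2.5 M

    gas phase ⇌ dissolved gas, rate k1*(csat - [dissolved gas]) (k1 = 0.220 s⁻¹, csat = 12 mM)
    substrate + dissolved gas + free catalyst → free catalyst + target (k2 = 11200 M⁻² s⁻¹)
    free catalyst + target → spent catalyst (k3 = 0.0647 M⁻¹ s⁻¹)
    dissolved gas → decomposed reagent (k4 = 0.00526 s⁻¹)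
    substrate + target → side product (k5 = 0.0388 M⁻¹ s⁻¹)

- [target] at the end for Thursday's, Tuesday's, Monday's, Sunday's, Wednesday's, in this order
- how the row runs (falls all the way / rises, then falls / hardly changes / falls, then rises / rises all the way)

- a species is counted by the substrate in it: one side product counts as two
- at the start none of the gas is dissolved
- "hardly changes" means that all values lie within two and a half points (for a concentration: within two and a half percent of the largest)
- run time (Thursday's): 2.5 min

I start from Wednesday's and reckon rates. Gas enters the liquid, at first free of dissolved gas, at 2.64 mM s⁻¹. In Wednesday's a dissolved gas lasts 0.00794 s against the catalysed step, far shorter than the 4.55 s of transfer or the 190 s of decomposition, so target starts at the rate of this gas feed.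

What slows its net gain is the side reaction: in Wednesday's a target lasts 10.3 s among the substrate. That is the holding time, one over the side-reaction constant times the substrate concentration, the pseudo-first-order life of target. Beside it, the loss of target to the catalyst in Wednesday's is at the start a correction of 0.300%.

The net rate of target falls by a factor e in each holding time, and Wednesday's run lasts 14.6 of them, so target comes close to where loss equals feed, at feed times holding time: 0.0272 M. The larger correction in Wednesday's is the fall of the substrate. At that balance the substrate falls at twice the feed, by 31.7% of Wednesday's charge over the run, which by the end of the run lengthens the holding time by a factor 1.46. I commit to 0.0398 M for Wednesday's.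

In Tuesday's the holding time is 322 s, longer than the run, and the charge is fed in 30.3 s, so target stays close to 0.080 M. In Thursday's the holding time of 859 s is longer still, so target stays close to 0.030 M. Tuesday's stands above both Thursday's and Wednesday's, so I expect the row to rise, then fall; Monday's and Sunday's I leave unreckoned.

The forecast, whose side reaction “holds target near the balance of supply and removal”, gives 0.0289 M, 0.075 M, 0.19 M, 0.163 M and 0.04 M, a row that rises, then falls.

The flasks give 0.0287 M, 0.0749 M, 0.190 M, 0.165 M and 0.0372 M, a row that rises, then falls, turning at 0.46 M of substrate. Wednesday's ends with substrate at 69.9% of its charge, which makes the holding time 14.7 s, shorter than the run of 150 s, and feed times that time is 0.0388 M beside a target of 0.0372 M. Sunday's ends with substrate at 24% of its charge and a holding time of 136 s, and there target, at 0.165 M, stands below feed times holding time, 0.359 M.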